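## Structural features

Cinnamtannin A2 (22) is a linear tetramer of (−)-epicatechin: four flavan-3-ol units, each a phloroglucinol-type ring A fused to a dihydropyran ring C that carries a catechol ring B on C2, joined by three C4→C8 bonds. Each of the three upper units has three contiguous stereocentres (C2, C3, C4; 2,3-cis, 3,4-trans; 2R,3R,4R in the top two, 2R,3R,4S in the third) and the bottom unit has two (2R,3R), eleven in all. Every interflavan C4 is a doubly benzylic methine between two tri-oxygenated arenes. The fragile elements are the sixteen phenols (the catechols oxidise readily under base and air), the C4–C8 bonds (acid re-ionises them, which causes cleavage and scrambling) and C2 (base opens ring C once the 4′-phenol is free). The monomer is available with C2 and C3 in place, so the real difficulty lies in making the interflavan bonds with control of site (C8 against C6), chain length and 4β configuration, and in handling very large polyether intermediates. The key step uses ring C of the top unit: O1–C8a–C4a–C4 is the skeleton of an ortho-quinone methide of ring A, and C2–C3 with its cis aryl and oxygen substituents is a Z-configured β-aryl enol ester. One [4+2] event therefore forms O1–C2 and C3–C4, closes the ring and sets C2, C3 and C4, while the C4–C8 bond to the trimer is already present as the substituent on the heterodiene terminus. The configuration of every numbered compound below was checked unit by unit against 22, and no change to connectivity or configuration of the key-step precursor or product was needed.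

## Logic of the disconnections

From 22 the nineteen O–benzyl bonds are cut first (21), then the single O–acyl bond at O3 of the top unit (20). All phenols and the three lower O3 atoms must stay masked through organolithium and acid steps, and benzyl ethers are the one mask that falls in a single neutral operation; the acetate is simply what the dienophile brings. The gain is a stable, chromatographable tetramer. The forward demand is that methanolysis comes before hydrogenolysis, so that base never meets free catechols, and that hydrogenolysis spares the benzylic O1–C2 and C4–C8 bonds.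

In 20 the O1–C2 and C3–C4 bonds of ring C of the top unit are cut. They are the two σ bonds of a [4+2] adduct between a heterodiene (19: O1, C8a, C4a, C4) and an alkene (18: C2, C3). One ring, three stereocentres and ring B leave together, and what remains (15) is a trimer with a benzylic alcohol on C8. The forward step must deliver four things at once: oxygen bonding to the aryl-bearing alkene carbon, retention of the alkene geometry, the inside orientation of the trimer on the heterodiene combined with endo approach, and attack on one face.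

In 15 the ortho phenol is masked as an allyl ether (14), and the bond between the carbinol carbon and C8 of the trimer is cut to an aryllithium (13) and an aldehyde (12); 13 comes from the aryl bromide 9. An allyl group is preferred to a silyl group because it cannot shift to the new alkoxide, so it cannot trigger loss of the benzylic oxygen under basic conditions, and it is removed under neutral conditions. The gain is that the whole top ring A arrives as one small aldehyde. The demand is that halogen–lithium exchange outruns benzylic deprotonation and that a hindered nucleophile adds to a doubly ortho-substituted aldehyde; the carbinol configuration is irrelevant.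

The two C4–C8 bonds of 9 are cut in turn, each giving the same electrophile 5 and a nucleophile with a free C8 (8, then 3). The bromine on C8 of 5 is deliberate: it blocks self-condensation of the electrophile and further growth of each product, and the bromine left on the last unit added is exactly the handle needed for 13, so no selective halogenation of a trimer is required. Between the couplings the bromine of 6 is exchanged for hydrogen (through 7) to free C8 in 8. The demand is attack at C8 and not C6, approach anti to the C3 benzyloxy group (4β), and a Lewis acid weak and cold enough not to re-ionise the bond already made.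

5 is simplified by removing the C4–O bond (4), the C8–Br bond (3), the O3 benzyl (2) and the four phenolic benzyls (1). Since 1 already holds C2 and C3, the route never has to create these centres in the three lower units. The demand is phenol-selective benzylation without C2 epimerisation, C8-selective bromination and C4-selective oxidation.

12 is cut at the O–allyl bond (11) and at two O–benzyl bonds (10). The three phenols are told apart by the hydrogen bond that one ortho hydroxyl makes to the formyl group, which makes it the last to be alkylated.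

18 is cut at the enol C–O bond to a terminal alkyne (17) and a carboxylic acid, and 17 at the triple bond to the aldehyde 16 by one-carbon homologation. The demand is anti-Markovnikov, Z-selective addition to the alkyne.

## Other disconnections considered

Alternative 1: The four O1–C2 bonds are cut, leaving an open-chain tetraene A1 in which each ring B hangs on a Z-alkene, each C8a oxygen is a tert-butyldimethylsilyl ether and the three diarylmethine C4 centres are already set. In the forward step [N,N′-bis(3,5-di-tert-butylsalicylidene)-1,2-cyclohexanediaminato]manganese chloride A2 (a complex of trivalent manganese) with hypochlorite as oxidant would epoxidise the four alkenes, and fluoride would free the four phenoxides, each opening its own epoxide at benzylic C2 to give hexadeca-O-benzylcinnamtannin A2 A3.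
- In favour: four rings and eight stereocentres form in one operation. The 2,3-cis relation follows stereospecifically from SN2 opening of a cis-epoxide, which is the equal of or better than the chosen plan, where it depends on the cycloaddition staying concerted. The 3-hydroxyls emerge free, so only hydrogenolysis remains after the key step, one step fewer than from 20.
- Against: the three C4 centres of A1 are isolated stereocentres that must be made enantioselectively in an open chain, without the cyclic cation that controls them in steps 5 and 7. Epoxidation of aryl-conjugated Z-alkenes by this catalyst class passes through an intermediate that can rotate and so lose the cis geometry, and the selectivity must hold four times over, each time against a nearby C4 centre. The oxidant may chlorinate the electron-rich rings, the para-alkoxyaryl epoxides are prone to rearrangement by hydride shift, and 5-exo attack at C3 competes with the 6-endo opening wanted.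
- Comparison: on structure it builds more per step; on mechanism the ring closure itself is better defined, but it needs more independent selectivity events than the single cycloaddition of 15. On step economy the gain after the key step would be outweighed by the length of a route to A1, which would exceed that to 15.

Alternative 2: The C4–C4a bonds of the three upper units are cut, giving the tris(trans-epoxide) A4, an open chain of three aryl glycidyl ethers attached to C8 of a penta-O-benzylepicatechin unit. In the forward step a Lewis acid of the boron trifluoride type would open each benzylic epoxide, and the free ortho carbon of each phloroglucinol ether ring would attack C4 (intramolecular Friedel–Crafts, 6-endo) to give heptadeca-O-benzylcinnamtannin A2 A5.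
- In favour: three rings close at once, and the 3-hydroxyl is delivered free and anti to the new C4–C4a bond. The closure is intramolecular and needs no control of heterodiene geometry, so on the 3,4-trans relation this plan is the more secure of the two. One hydrogenolysis would finish the synthesis, again one step fewer than from 20.
- Against: each epoxide carbon C4 bears a 2,4,6-trioxygenated aryl group, so opening will go through a free cation, with loss of stereospecificity and a 1,2-hydride shift as a competing path. The C2–O1 bond of A4 is a para-alkoxybenzyl aryl ether, which the same Lewis acid can ionise, putting C2 at risk. A4 itself holds nine stereocentres in an acyclic array (three C2 ether centres and three epoxides) that would each need a separate asymmetric step.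
- Comparison: on structure the alternative forms three rings against one; on mechanism it is better at C3/C4 but worse at C2, which the chosen plan takes from the alkene geometry. On step economy the preparation of A4 would cost far more than the thirteen steps that lead to 15 and 18.

Alternative 3: The three C2–C1′ bonds are cut, giving the tris-lactone A6, in which the upper three units are 3-benzyloxy-4-arylchroman-2-ones. In the forward step the trivalent cerium reagent 3,4-bis(benzyloxy)phenylcerium dichloride A7 would add to the three lactone carbonyls, and ionic hydrogenation of the three lactols (a trialkylsilane and a Lewis acid) would give eicosa-O-benzylcinnamtannin A2 A8.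
- In favour: ring B is introduced last, which is better than the chosen plan for making analogues. C3 and C4 are fixed beforehand, and A8 is one hydrogenolysis from the target against two steps from 20.
- Against: an aryl ester is being attacked, so the tetrahedral intermediate can collapse by ring opening and take up a second aryl group, and the α-alkoxy lactone can enolise and lose its C3 configuration. In the reduction, hydride must reach the 2-aryl oxocarbenium ion on the face syn to the C4 aryl group to give the 2,3-cis relation. Axial attack anti to the C3 benzyloxy group favours this, but the 1,3-diaxial clash with the C4 substituent opposes it, and proton loss from C3 competes. All of this must succeed three times.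
- Comparison: on structure it sets three C2 centres by substrate control where the chosen plan sets C2, C3 and C4 of one ring from alkene and heterodiene geometry. On mechanism the chosen cycloaddition has the closer precedent. On step economy the end-game is equal or better, but A6 still needs three C4–C8 bonds made on lactone units, for which no short route is apparent.

Key step: step 14

Assumption: whichever enantiomer of the phosphoric acid leaves open the face of 19 leading to the 4β (4R) linkage is the one used; the rest of the route does not depend on which it is.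

## Route

Step 1
Reactants: 1 (−)-epicatechin
Product: 2 5,7,3′,4′-tetra-O-benzyl-(−)-epicatechin
Conditions: BnBr (4.2 equiv), K2CO3, DMF, 0 °C → rt
Reagents that add atoms: benzyl bromide, BrCc1ccccc1
Why: Williamson etherification; carbonate deprotonates the four phenols but not the secondary 3-OH, and the mild base and temperature should avoid C2 epimerisation; no stereocentre is touched.

Step 2
Reactants: 2 5,7,3′,4′-tetra-O-benzyl-(−)-epicatechin
Product: 3 3,5,7,3′,4′-penta-O-benzyl-(−)-epicatechin
Conditions: NaH, BnBr, DMF, 0 °C → rt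
Reagents that add atoms: benzyl bromide, BrCc1ccccc1
Why: Williamson etherification of the secondary alkoxide; an ether at O3 is needed because esters and free hydroxyls would not survive the aryllithium steps, and with all phenols capped no base-induced ring opening at C2 is possible.

Step 3
Reactants: 3 3,5,7,3′,4′-penta-O-benzyl-(−)-epicatechin
Product: 4 8-bromo-3,5,7,3′,4′-penta-O-benzylepicatechin
Conditions: NBS (1.0 equiv), CH2Cl2, −78 → 0 °C
Reagents that add atoms: N-bromosuccinimide, O=C1CCC(=O)N1Br
Why: Electrophilic aromatic bromination; C8, flanked by O1 and the C7 benzyloxy group, is the most nucleophilic position of ring A, so one equivalent at low temperature should give the 8-bromide, which later serves as cap and as lithiation handle.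

Step 4
Reactants: 4 8-bromo-3,5,7,3′,4′-penta-O-benzylepicatechin
Product: 5 8-bromo-4β-(2-ethoxyethoxy)-3,5,7,3′,4′-penta-O-benzylepicatechin
Conditions: DDQ (2 equiv), 2-ethoxyethanol (5 equiv), CH2Cl2, rt
Reagents that add atoms: 2-ethoxyethanol, CCOCCO
Why: Benzylic oxidation by hydride abstraction from C4; the cation, stabilised by the ortho and para oxygens of ring A, is trapped by the alcohol anti to the C3 benzyloxy group. The new C4 centre is lost again on ionisation in steps 5 and 7, so its configuration is of no consequence.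

Step 5
Reactants: 5 8-bromo-4β-(2-ethoxyethoxy)-3,5,7,3′,4′-penta-O-benzylepicatechin; 3 3,5,7,3′,4′-penta-O-benzyl-(−)-epicatechin (1.5 equiv)
Product: 6 8-bromo-deca-O-benzylprocyanidin B2 (bromine on C8 of the upper unit)
Conditions: TMSOTf (0.2 equiv), CH2Cl2, −78 → −40 °C; Et3N quench
Reagents that add atoms: none
Why: Lewis-acid-promoted Friedel–Crafts alkylation; the C4 cation from 5 is attacked by C8 of 3 on the face anti to the C3 benzyloxy group, which sets the new C4 as 4β (3,4-trans). The bromine on 5 prevents self-condensation and further growth of the product.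

Step 6
Reactants: 6 8-bromo-deca-O-benzylprocyanidin B2
Product: 8 deca-O-benzylprocyanidin B2, via 8-lithio dimer 7 (not isolated)
Conditions: n-BuLi (1.2 equiv), THF, −78 °C; then H2O
Reagents that add atoms: none
Why: Bromine–lithium exchange at −78 °C is faster than deprotonation of benzyl ethers, and protonation of the aryllithium frees C8 of the upper unit for the next chain extension; no stereocentre is involved.

Step 7
Reactants: 5 8-bromo-4β-(2-ethoxyethoxy)-3,5,7,3′,4′-penta-O-benzylepicatechin; 8 deca-O-benzylprocyanidin B2 (1.2 equiv)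
Product: 9 8-bromo-pentadeca-O-benzylprocyanidin C1 (bromine on C8 of the top unit)
Conditions: TMSOTf (0.2 equiv), CH2Cl2, −78 → −40 °C; Et3N quench
Reagents that add atoms: none
Why: The same Friedel–Crafts alkylation; the only free C8 of 8 is more nucleophilic than any C6, and attack anti to the C3 benzyloxy group again gives the 4β linkage. The catalytic acid at low temperature should leave the existing interflavan bond intact, and the bromine cap stops further growth.

Step 8
Reactants: 10 2,4,6-trihydroxybenzaldehyde
Product: 11 4,6-bis(benzyloxy)-2-hydroxybenzaldehyde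
Conditions: BnBr (2.1 equiv), K2CO3, DMF, 0 °C → rt
Reagents that add atoms: benzyl bromide, BrCc1ccccc1
Why: Williamson etherification; the para hydroxyl and one ortho hydroxyl react, and the remaining ortho hydroxyl, held in a hydrogen bond to the formyl group, is much less nucleophilic and should stay free.

Step 9
Reactants: 11 4,6-bis(benzyloxy)-2-hydroxybenzaldehyde
Product: 12 2-(allyloxy)-4,6-bis(benzyloxy)benzaldehyde
Conditions: allyl bromide, K2CO3, DMF, 50 °C
Reagents that add atoms: allyl bromide, C=CCBr
Why: Williamson etherification of the hydrogen-bonded phenol under more forcing conditions; the allyl group will not migrate to the alkoxide formed in step 10 and is cleaved later under neutral conditions that leave benzyl ethers alone.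

Step 10
Reactants: 9 8-bromo-pentadeca-O-benzylprocyanidin C1; 12 2-(allyloxy)-4,6-bis(benzyloxy)benzaldehyde (2 equiv)
Product: 14 [2-(allyloxy)-4,6-bis(benzyloxy)phenyl](pentadeca-O-benzylprocyanidin C1-8-yl)methanol (both carbinol epimers), via 8-lithio trimer 13 (not isolated)
Conditions: n-BuLi (1.1 equiv), THF, −78 °C; then 12, −78 → −40 °C; then H2O
Reagents that add atoms: none
Why: Bromine–lithium exchange followed by 1,2-addition of the aryllithium to a non-enolisable aldehyde. The carbinol centre forms as a mixture of epimers, which does not matter because it becomes trigonal in step 14.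

Step 11
Reactants: 14 [2-(allyloxy)-4,6-bis(benzyloxy)phenyl](pentadeca-O-benzylprocyanidin C1-8-yl)methanol
Product: 15 [4,6-bis(benzyloxy)-2-hydroxyphenyl](pentadeca-O-benzylprocyanidin C1-8-yl)methanol (both carbinol epimers)
Conditions: Pd(PPh3)4 (5 mol %), morpholine (5 equiv), THF, rt; base-washed silica
Reagents that add atoms: none
Why: Tsuji–Trost deallylation; zerovalent palladium ionises the allyl aryl ether to a π-allyl complex, which morpholine captures. The neutral to slightly basic medium should keep the acid-labile doubly benzylic alcohol and all benzyl ethers intact.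

Step 12
Reactants: 16 3,4-bis(benzyloxy)benzaldehyde
Product: 17 1,2-bis(benzyloxy)-4-ethynylbenzene
Conditions: dimethyl (1-diazo-2-oxopropyl)phosphonate, K2CO3, MeOH/THF, rt
Reagents that add atoms: dimethyl (1-diazo-2-oxopropyl)phosphonate, COP(=O)(OC)C(=[N+]=[N-])C(C)=O
Why: Ohira–Bestmann variant of the Seyferth–Gilbert homologation; the diazomethylphosphonate anion formed in the flask adds to the aldehyde, and the alkylidene carbene formed after loss of phosphate and nitrogen rearranges to the terminal alkyne.

Step 13
Reactants: 17 1,2-bis(benzyloxy)-4-ethynylbenzene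
Product: 18 (Z)-2-[3,4-bis(benzyloxy)phenyl]ethenyl acetate
Conditions: AcOH (1.5 equiv), Ru(2-methylallyl)2[Ph2P(CH2)4PPh2] (2 mol %), PhMe, 60 °C
Reagents that add atoms: acetic acid, CC(=O)O
Why: Ruthenium-catalysed anti-Markovnikov addition of a carboxylic acid to a terminal alkyne through a ruthenium vinylidene; carboxylate attack at the metal-bound carbon and protonolysis with retention are known to give the Z-enol ester with this catalyst class.

Step 14
Reactants: 15 [4,6-bis(benzyloxy)-2-hydroxyphenyl](pentadeca-O-benzylprocyanidin C1-8-yl)methanol; 18 (Z)-2-[3,4-bis(benzyloxy)phenyl]ethenyl acetate (3 equiv)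
Product: 20 nonadeca-O-benzylcinnamtannin A2 3-O-acetate (acetate on O3 of the top unit), via ortho-quinone methide 19 (not isolated)
Conditions: 3,3′-bis(2,4,6-triisopropylphenyl)-1,1′-binaphthyl-2,2′-diyl hydrogen phosphate (10 mol %, the enantiomer that gives the 4β linkage), 4 Å MS, PhMe, 0 °C → rt
Reagents that add atoms: none
Why: The phosphoric acid protonates the doubly benzylic hydroxyl of 15, the sieves take up the water that is lost, and the ortho-quinone methide 19 (in its protonated form a bis(trialkoxyaryl)methyl cation) stays hydrogen-bonded or ion-paired to the chiral phosphate. The closest known reaction type is the chiral-phosphoric-acid-catalysed inverse-electron-demand hetero-Diels–Alder reaction of ortho-quinone methides, generated in situ from ortho-hydroxybenzylic alcohols, with styrenes and enol derivatives to give chromans. Ring C closes by intermolecular [4+2] cycloaddition across O1 and C4 of the heterodiene, with C3–C4 bonding advanced and O1–C2 bonding following in the same asynchronous step (in the stepwise limit the phenolic oxygen captures the C2 benzylic cation in a six-membered closure). The regiochemistry follows from the para-benzyloxy group of 18, which makes the benzylic carbon the terminus that carries positive charge and the acetoxy-bearing carbon the nucleophilic one, acetoxy being a far weaker donor. C2 and C3 come out cis because addition to the Z-alkene is suprafacial. C4 comes out trans to C3 because allylic strain with the C5 benzyloxy group turns the trimer-aryl substituent of 19 syn to the C8a carbonyl (the inside position), and endo approach of 18 then places ring B and the acetate on the side opposite to it. The absolute sense at C4, and with it at C2 and C3, is set by the face of 19 that the phosphate leaves open, the remote stereocentres of the trimer adding only a weak bias. The step also needs chemoselectivity over Friedel–Crafts capture of 19 by free C6 positions and over self-condensation, which the excess of 18, moderate dilution and the low electrophilicity of the donor-rich heterodiene should secure.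

Step 15
Reactants: 20 nonadeca-O-benzylcinnamtannin A2 3-O-acetate
Product: 21 nonadeca-O-benzylcinnamtannin A2 (3-OH of the top unit free)
Conditions: NaOMe (0.5 equiv), MeOH/THF, rt → 40 °C
Reagents that add atoms: none
Why: Base-catalysed transesterification of the secondary acetate by acyl–oxygen cleavage, so C3 keeps its configuration; benzyl ethers and interflavan bonds are inert to methoxide, and no free phenol is present yet.

Step 16
Reactants: 21 nonadeca-O-benzylcinnamtannin A2
Product: 22 cinnamtannin A2
Conditions: H2 (1 atm), Pd(OH)2/C, THF/MeOH/H2O, rt; filtration and lyophilisation under argon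
Reagents that add atoms: none
Why: Hydrogenolysis of the sixteen aryl and three alkyl benzyl ethers under neutral conditions; the benzylic O1–C2 and C4–C8 bonds of flavans should survive these mild conditions, and the aqueous co-solvent keeps the increasingly polar intermediates in solution. No stereocentre is touched.

## Compound list

1 | (−)-epicatechin, (2R,3R)-2-(3,4-dihydroxyphenyl)chromane-3,5,7-triol | Oc1cc(O)c2c(c1)O[C@H](c1ccc(O)c(O)c1)[C@H](O)C2 | starting material

2 | 5,7,3′,4′-tetra-O-benzyl-(−)-epicatechin (3-OH free, 2,3-cis) | c3ccccc3COc1cc(OCc3ccccc3)c2c(c1)O[C@H](c1ccc(OCc3ccccc3)c(OCc3ccccc3)c1)[C@H](O)C2 | intermediate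

3 | 3,5,7,3′,4′-penta-O-benzyl-(−)-epicatechin | c3ccccc3COc1cc(OCc3ccccc3)c2c(c1)O[C@H](c1ccc(OCc3ccccc3)c(OCc3ccccc3)c1)[C@H](OCc3ccccc3)C2 | intermediate

4 | 8-bromo-3,5,7,3′,4′-penta-O-benzylepicatechin | Brc1c(OCc3ccccc3)cc(OCc3ccccc3)c2c1O[C@H](c1ccc(OCc3ccccc3)c(OCc3ccccc3)c1)[C@H](OCc3ccccc3)C2 | intermediate

5 | 8-bromo-4β-(2-ethoxyethoxy)-3,5,7,3′,4′-penta-O-benzylepicatechin (C4 alkoxy trans to the C3 benzyloxy group) | Brc1c(OCc3ccccc3)cc(OCc3ccccc3)c2c1O[C@H](c1ccc(OCc3ccccc3)c(OCc3ccccc3)c1)[C@H](OCc3ccccc3)[C@H]2OCCOCC | intermediate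

6 | 8-bromo-deca-O-benzylprocyanidin B2, penta-O-benzylepicatechin-(4β→8)-penta-O-benzylepicatechin with bromine on C8 of the upper unit | Brc1c(OCc3ccccc3)cc(OCc3ccccc3)c2c1O[C@H](c1ccc(OCc3ccccc3)c(OCc3ccccc3)c1)[C@H](OCc3ccccc3)[C@H]2c1c(OCc3ccccc3)cc(OCc3ccccc3)c2c1O[C@H](c1ccc(OCc3ccccc3)c(OCc3ccccc3)c1)[C@H](OCc3ccccc3)C2 | intermediate

7 | 8-lithio-deca-O-benzylprocyanidin B2 (lithium on C8 of the upper unit) | [Li]c1c(OCc3ccccc3)cc(OCc3ccccc3)c2c1O[C@H](c1ccc(OCc3ccccc3)c(OCc3ccccc3)c1)[C@H](OCc3ccccc3)[C@H]2c1c(OCc3ccccc3)cc(OCc3ccccc3)c2c1O[C@H](c1ccc(OCc3ccccc3)c(OCc3ccccc3)c1)[C@H](OCc3ccccc3)C2 | intermediate (not isolated)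

8 | deca-O-benzylprocyanidin B2 | c3ccccc3COc1cc(OCc3ccccc3)c2c(c1)O[C@H](c1ccc(OCc3ccccc3)c(OCc3ccccc3)c1)[C@H](OCc3ccccc3)[C@H]2c1c(OCc3ccccc3)cc(OCc3ccccc3)c2c1O[C@H](c1ccc(OCc3ccccc3)c(OCc3ccccc3)c1)[C@H](OCc3ccccc3)C2 | intermediate

9 | 8-bromo-pentadeca-O-benzylprocyanidin C1, three penta-O-benzylepicatechin units joined 4β→8 with bromine on C8 of the top unit | Brc1c(OCc3ccccc3)cc(OCc3ccccc3)c2c1O[C@H](c1ccc(OCc3ccccc3)c(OCc3ccccc3)c1)[C@H](OCc3ccccc3)[C@H]2c1c(OCc3ccccc3)cc(OCc3ccccc3)c2c1O[C@H](c1ccc(OCc3ccccc3)c(OCc3ccccc3)c1)[C@H](OCc3ccccc3)[C@H]2c1c(OCc3ccccc3)cc(OCc3ccccc3)c2c1O[C@H](c1ccc(OCc3ccccc3)c(OCc3ccccc3)c1)[C@H](OCc3ccccc3)C2 | intermediate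

10 | 2,4,6-trihydroxybenzaldehyde | O=Cc1c(O)cc(O)cc1O | starting material

11 | 4,6-bis(benzyloxy)-2-hydroxybenzaldehyde | O=Cc1c(O)cc(OCc2ccccc2)cc1OCc1ccccc1 | intermediate

12 | 2-(allyloxy)-4,6-bis(benzyloxy)benzaldehyde | C=CCOc1cc(OCc2ccccc2)cc(OCc2ccccc2)c1C=O | intermediate

13 | 8-lithio-pentadeca-O-benzylprocyanidin C1 (lithium on C8 of the top unit) | [Li]c1c(OCc3ccccc3)cc(OCc3ccccc3)c2c1O[C@H](c1ccc(OCc3ccccc3)c(OCc3ccccc3)c1)[C@H](OCc3ccccc3)[C@H]2c1c(OCc3ccccc3)cc(OCc3ccccc3)c2c1O[C@H](c1ccc(OCc3ccccc3)c(OCc3ccccc3)c1)[C@H](OCc3ccccc3)[C@H]2c1c(OCc3ccccc3)cc(OCc3ccccc3)c2c1O[C@H](c1ccc(OCc3ccccc3)c(OCc3ccccc3)c1)[C@H](OCc3ccccc3)C2 | intermediate (not isolated)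

14 | [2-(allyloxy)-4,6-bis(benzyloxy)phenyl](pentadeca-O-benzylprocyanidin C1-8-yl)methanol, both epimers at the carbinol carbon | c3ccccc3COc1cc(OCc3ccccc3)c(c(OCC=C)c1)C(O)c1c(OCc3ccccc3)cc(OCc3ccccc3)c2c1O[C@H](c1ccc(OCc3ccccc3)c(OCc3ccccc3)c1)[C@H](OCc3ccccc3)[C@H]2c1c(OCc3ccccc3)cc(OCc3ccccc3)c2c1O[C@H](c1ccc(OCc3ccccc3)c(OCc3ccccc3)c1)[C@H](OCc3ccccc3)[C@H]2c1c(OCc3ccccc3)cc(OCc3ccccc3)c2c1O[C@H](c1ccc(OCc3ccccc3)c(OCc3ccccc3)c1)[C@H](OCc3ccccc3)C2 | intermediate

15 | [4,6-bis(benzyloxy)-2-hydroxyphenyl](pentadeca-O-benzylprocyanidin C1-8-yl)methanol, both epimers at the carbinol carbon | c3ccccc3COc1cc(OCc3ccccc3)c(c(O)c1)C(O)c1c(OCc3ccccc3)cc(OCc3ccccc3)c2c1O[C@H](c1ccc(OCc3ccccc3)c(OCc3ccccc3)c1)[C@H](OCc3ccccc3)[C@H]2c1c(OCc3ccccc3)cc(OCc3ccccc3)c2c1O[C@H](c1ccc(OCc3ccccc3)c(OCc3ccccc3)c1)[C@H](OCc3ccccc3)[C@H]2c1c(OCc3ccccc3)cc(OCc3ccccc3)c2c1O[C@H](c1ccc(OCc3ccccc3)c(OCc3ccccc3)c1)[C@H](OCc3ccccc3)C2 | intermediate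

16 | 3,4-bis(benzyloxy)benzaldehyde | O=Cc1ccc(OCc2ccccc2)c(OCc2ccccc2)c1 | starting material

17 | 1,2-bis(benzyloxy)-4-ethynylbenzene | C#Cc1ccc(OCc2ccccc2)c(OCc2ccccc2)c1 | intermediate

18 | (Z)-2-[3,4-bis(benzyloxy)phenyl]ethenyl acetate | CC(=O)O/C=C\c1ccc(OCc2ccccc2)c(OCc2ccccc2)c1 | intermediate

19 | (Z)-3,5-bis(benzyloxy)-6-[(pentadeca-O-benzylprocyanidin C1-8-yl)methylidene]cyclohexa-2,4-dien-1-one, trimer aryl syn to the carbonyl | O=C1C=C(OCc3ccccc3)C=C(OCc3ccccc3)/C1=C/c1c(OCc3ccccc3)cc(OCc3ccccc3)c2c1O[C@H](c1ccc(OCc3ccccc3)c(OCc3ccccc3)c1)[C@H](OCc3ccccc3)[C@H]2c1c(OCc3ccccc3)cc(OCc3ccccc3)c2c1O[C@H](c1ccc(OCc3ccccc3)c(OCc3ccccc3)c1)[C@H](OCc3ccccc3)[C@H]2c1c(OCc3ccccc3)cc(OCc3ccccc3)c2c1O[C@H](c1ccc(OCc3ccccc3)c(OCc3ccccc3)c1)[C@H](OCc3ccccc3)C2 | intermediate (not isolated)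

20 | nonadeca-O-benzylcinnamtannin A2 3-O-acetate: all sixteen phenols and O3 of the three lower units benzylated, O3 of the top unit acetylated; 2,3-cis-3,4-trans top unit, 4β→8 throughout | c3ccccc3COc1cc(OCc3ccccc3)c2c(c1)O[C@H](c1ccc(OCc3ccccc3)c(OCc3ccccc3)c1)[C@H](OC(C)=O)[C@H]2c1c(OCc3ccccc3)cc(OCc3ccccc3)c2c1O[C@H](c1ccc(OCc3ccccc3)c(OCc3ccccc3)c1)[C@H](OCc3ccccc3)[C@H]2c1c(OCc3ccccc3)cc(OCc3ccccc3)c2c1O[C@H](c1ccc(OCc3ccccc3)c(OCc3ccccc3)c1)[C@H](OCc3ccccc3)[C@H]2c1c(OCc3ccccc3)cc(OCc3ccccc3)c2c1O[C@H](c1ccc(OCc3ccccc3)c(OCc3ccccc3)c1)[C@H](OCc3ccccc3)C2 | intermediate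

21 | nonadeca-O-benzylcinnamtannin A2 (3-OH of the top unit free) | c3ccccc3COc1cc(OCc3ccccc3)c2c(c1)O[C@H](c1ccc(OCc3ccccc3)c(OCc3ccccc3)c1)[C@H](O)[C@H]2c1c(OCc3ccccc3)cc(OCc3ccccc3)c2c1O[C@H](c1ccc(OCc3ccccc3)c(OCc3ccccc3)c1)[C@H](OCc3ccccc3)[C@H]2c1c(OCc3ccccc3)cc(OCc3ccccc3)c2c1O[C@H](c1ccc(OCc3ccccc3)c(OCc3ccccc3)c1)[C@H](OCc3ccccc3)[C@H]2c1c(OCc3ccccc3)cc(OCc3ccccc3)c2c1O[C@H](c1ccc(OCc3ccccc3)c(OCc3ccccc3)c1)[C@H](OCc3ccccc3)C2 | intermediate

22 | cinnamtannin A2, epicatechin-(4β→8)-epicatechin-(4β→8)-epicatechin-(4β→8)-epicatechin | Oc1cc(O)c2c(c1)O[C@H](c1ccc(O)c(O)c1)[C@H](O)[C@H]2c1c(O)cc(O)c2c1O[C@H](c1ccc(O)c(O)c1)[C@H](O)[C@H]2c1c(O)cc(O)c2c1O[C@H](c1ccc(O)c(O)c1)[C@H](O)[C@H]2c1c(O)cc(O)c2c1O[C@H](c1ccc(O)c(O)c1)[C@H](O)C2 | target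

## Step count and least certain steps

Total step count: 16. Longest linear sequence: 12 steps (steps 1, 2, 3, 4, 5, 6, 7, 10, 11, 14, 15, 16, from 1 to 22).

Step 14 (key step). Several things could go wrong.
- Addition may become stepwise, because the para-alkoxybenzyl cation at C2 is long-lived; bond rotation before ring closure would erase the cis relation at C2/C3.
- Approach to the wrong face of C4, exo approach, or reaction through the other heterodiene geometry would give the 3,4-cis relation or the antipodal top unit.
- The acetoxy group could partly reverse the polarity of the alkene.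
- The cation could be consumed by Friedel–Crafts attack of the free C6 positions.

The fallback gives up the cycloaddition for the cationic chain extension already used twice. It sets out from 9: bromine–lithium exchange (13) and protonation with water would give pentadeca-O-benzylprocyanidin C1 F1. F1 and 5 with catalytic TMSOTf in CH2Cl2 at low temperature would give the capped tetramer eicosa-O-benzyl-8-bromocinnamtannin A2 F2, in which the new C4 is again set anti to the C3 benzyloxy group. Hydrogenolysis of F2 over Pd(OH)2/C with NaHCO3 as buffer would remove the bromine and all twenty benzyl groups and come back to the route at 22.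

Step 10. The aryllithium 13 is hindered by O1 and the C7 benzyloxy group, and the aldehyde 12 carries two ortho substituents. Slow addition would leave 13 open to protonation by adventitious acid or by benzylic hydrogens, returning reduced trimer, and small-scale work with a molecule of this size makes quantitative exchange hard to ensure. The fallback reverses the polarity. It sets out from 9: 13 would be trapped with excess N,N-dimethylformamide, a small electrophile, to give pentadeca-O-benzylprocyanidin C1-8-carbaldehyde F3. Commercial 3,5-bis(benzyloxy)phenol with EtMgBr in toluene/CH2Cl2 would give bromomagnesium 3,5-bis(benzyloxy)phenoxide F4, which should add to F3 through its ortho carbon in a chelated six-membered transition state (ortho-selective hydroxyalkylation of a magnesium phenoxide). This would come back to the route at 15 and bypass 14 and step 11.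

Step 16. Nineteen benzyl ethers must fall; partly debenzylated intermediates may lose solubility or bind to the catalyst so that hydrogenolysis stalls, and forcing the reaction risks hydrogenolytic opening of benzylic O1–C2 bonds. Separating the free tetramer from partly benzylated material is difficult. The fallback sets out from 21: the crude hydrogenolysis product would be acetylated (Ac2O, pyridine) to cinnamtannin A2 eicosaacetate F5, which can be purified on silica away from benzyl-containing material. Methanolysis with K2CO3 in degassed MeOH at 0 °C, followed by an acidic ion-exchange resin, would then come back to the route at 22.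

Step 8. Partial benzylation of a symmetrical triphenol relies on a hydrogen bond for selectivity; under- and over-alkylation and C-benzylation of the phloroglucinol ring may erode the outcome. The fallback sets out from 10: exhaustive benzylation (excess BnBr, K2CO3, DMF) would give 2,4,6-tris(benzyloxy)benzaldehyde F6, and chelation-directed cleavage of one ortho benzyl ether with MgBr2·OEt2 in toluene/ether would come back to the route at 11.

Step 4. The bromine lowers the donor ability of ring A, so hydride abstraction from C4 may be sluggish, and longer exposure to the oxidant invites over-oxidation at C4. The fallback changes the order of events. It sets out from 3: oxidation with DDQ and 2-ethoxyethanol before bromination would give 4β-(2-ethoxyethoxy)-3,5,7,3′,4′-penta-O-benzylepicatechin F7, and bromination of F7 with NBS at −78 °C at C8 would come back to the route at 5.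

## Further compounds

F1 | step 14 | pentadeca-O-benzylprocyanidin C1 | c3ccccc3COc1cc(OCc3ccccc3)c2c(c1)O[C@H](c1ccc(OCc3ccccc3)c(OCc3ccccc3)c1)[C@H](OCc3ccccc3)[C@H]2c1c(OCc3ccccc3)cc(OCc3ccccc3)c2c1O[C@H](c1ccc(OCc3ccccc3)c(OCc3ccccc3)c1)[C@H](OCc3ccccc3)[C@H]2c1c(OCc3ccccc3)cc(OCc3ccccc3)c2c1O[C@H](c1ccc(OCc3ccccc3)c(OCc3ccccc3)c1)[C@H](OCc3ccccc3)C2

F2 | step 14 | eicosa-O-benzyl-8-bromocinnamtannin A2 (bromine on C8 of the top unit) | Brc1c(OCc3ccccc3)cc(OCc3ccccc3)c2c1O[C@H](c1ccc(OCc3ccccc3)c(OCc3ccccc3)c1)[C@H](OCc3ccccc3)[C@H]2c1c(OCc3ccccc3)cc(OCc3ccccc3)c2c1O[C@H](c1ccc(OCc3ccccc3)c(OCc3ccccc3)c1)[C@H](OCc3ccccc3)[C@H]2c1c(OCc3ccccc3)cc(OCc3ccccc3)c2c1O[C@H](c1ccc(OCc3ccccc3)c(OCc3ccccc3)c1)[C@H](OCc3ccccc3)[C@H]2c1c(OCc3ccccc3)cc(OCc3ccccc3)c2c1O[C@H](c1ccc(OCc3ccccc3)c(OCc3ccccc3)c1)[C@H](OCc3ccccc3)C2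

F3 | step 10 | pentadeca-O-benzylprocyanidin C1-8-carbaldehyde (formyl on C8 of the top unit) | O=Cc1c(OCc3ccccc3)cc(OCc3ccccc3)c2c1O[C@H](c1ccc(OCc3ccccc3)c(OCc3ccccc3)c1)[C@H](OCc3ccccc3)[C@H]2c1c(OCc3ccccc3)cc(OCc3ccccc3)c2c1O[C@H](c1ccc(OCc3ccccc3)c(OCc3ccccc3)c1)[C@H](OCc3ccccc3)[C@H]2c1c(OCc3ccccc3)cc(OCc3ccccc3)c2c1O[C@H](c1ccc(OCc3ccccc3)c(OCc3ccccc3)c1)[C@H](OCc3ccccc3)C2

F4 | step 10 | bromomagnesium 3,5-bis(benzyloxy)phenoxide | Br[Mg]Oc1cc(OCc2ccccc2)cc(OCc2ccccc2)c1

F5 | step 16 | cinnamtannin A2 eicosaacetate | CC(=O)Oc1cc(OC(C)=O)c2c(c1)O[C@H](c1ccc(OC(C)=O)c(OC(C)=O)c1)[C@H](OC(C)=O)[C@H]2c1c(OC(C)=O)cc(OC(C)=O)c2c1O[C@H](c1ccc(OC(C)=O)c(OC(C)=O)c1)[C@H](OC(C)=O)[C@H]2c1c(OC(C)=O)cc(OC(C)=O)c2c1O[C@H](c1ccc(OC(C)=O)c(OC(C)=O)c1)[C@H](OC(C)=O)[C@H]2c1c(OC(C)=O)cc(OC(C)=O)c2c1O[C@H](c1ccc(OC(C)=O)c(OC(C)=O)c1)[C@H](OC(C)=O)C2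

F6 | step 8 | 2,4,6-tris(benzyloxy)benzaldehyde | O=Cc1c(OCc2ccccc2)cc(OCc2ccccc2)cc1OCc1ccccc1

F7 | step 4 | 4β-(2-ethoxyethoxy)-3,5,7,3′,4′-penta-O-benzylepicatechin | c3ccccc3COc1cc(OCc3ccccc3)c2c(c1)O[C@H](c1ccc(OCc3ccccc3)c(OCc3ccccc3)c1)[C@H](OCc3ccccc3)[C@H]2OCCOCC

A1 | alternative 1 | open-chain tetraene: four (Z)-2-[3,4-bis(benzyloxy)phenyl]ethenyl groups on C4 of four 5,7-bis(benzyloxy) rings A, each C8a oxygen as tert-butyldimethylsilyl ether, rings joined C4→C8 with the three C4 centres set | c1cc(OCc3ccccc3)c(OCc3ccccc3)cc1/C=C\[C@H](c1c(O[Si](C)(C)C(C)(C)C)cc(OCc3ccccc3)cc1OCc3ccccc3)c1c(OCc3ccccc3)cc(OCc3ccccc3)c(c1O[Si](C)(C)C(C)(C)C)[C@@H](/C=C\c1ccc(OCc3ccccc3)c(OCc3ccccc3)c1)c1c(OCc3ccccc3)cc(OCc3ccccc3)c(c1O[Si](C)(C)C(C)(C)C)[C@@H](/C=C\c1ccc(OCc3ccccc3)c(OCc3ccccc3)c1)c1c(OCc3ccccc3)cc(OCc3ccccc3)c(c1O[Si](C)(C)C(C)(C)C)C/C=C\c1ccc(OCc3ccccc3)c(OCc3ccccc3)c1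

A2 | alternative 1 | (S,S)-[N,N′-bis(3,5-di-tert-butylsalicylidene)-1,2-cyclohexanediaminato]manganese chloride (the antipode if the facial sense requires it) | CC(C)(C)c1cc(C=N[C@H]2CCCC[C@@H]2N=Cc2cc(C(C)(C)C)cc(C(C)(C)C)c2[O-])c([O-])c(C(C)(C)C)c1.[Mn+3].[Cl-]

A3 | alternative 1 | hexadeca-O-benzylcinnamtannin A2 (all phenols benzylated, four 3-OH free) | c3ccccc3COc1cc(OCc3ccccc3)c2c(c1)O[C@H](c1ccc(OCc3ccccc3)c(OCc3ccccc3)c1)[C@H](O)[C@H]2c1c(OCc3ccccc3)cc(OCc3ccccc3)c2c1O[C@H](c1ccc(OCc3ccccc3)c(OCc3ccccc3)c1)[C@H](O)[C@H]2c1c(OCc3ccccc3)cc(OCc3ccccc3)c2c1O[C@H](c1ccc(OCc3ccccc3)c(OCc3ccccc3)c1)[C@H](O)[C@H]2c1c(OCc3ccccc3)cc(OCc3ccccc3)c2c1O[C@H](c1ccc(OCc3ccccc3)c(OCc3ccccc3)c1)[C@H](O)C2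

A4 | alternative 2 | open-chain tris(trans-epoxide): three 3,5-bis(benzyloxy)phenyl ethers of 1-[3,4-bis(benzyloxy)phenyl]-2,3-epoxypropan-1-ol units, linked epoxide C4 to aryl C8, the last epoxide on C8 of penta-O-benzylepicatechin | c3ccccc3COc1cc(OCc3ccccc3)cc(c1)O[C@H](c1ccc(OCc3ccccc3)c(OCc3ccccc3)c1)[C@@H]4O[C@H]4c1c(OCc3ccccc3)cc(OCc3ccccc3)cc1O[C@H](c1ccc(OCc3ccccc3)c(OCc3ccccc3)c1)[C@@H]4O[C@H]4c1c(OCc3ccccc3)cc(OCc3ccccc3)cc1O[C@H](c1ccc(OCc3ccccc3)c(OCc3ccccc3)c1)[C@@H]4O[C@H]4c1c(OCc3ccccc3)cc(OCc3ccccc3)c2c1O[C@H](c1ccc(OCc3ccccc3)c(OCc3ccccc3)c1)[C@H](OCc3ccccc3)C2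

A5 | alternative 2 | heptadeca-O-benzylcinnamtannin A2 (all phenols and the bottom O3 benzylated, three upper 3-OH free) | c3ccccc3COc1cc(OCc3ccccc3)c2c(c1)O[C@H](c1ccc(OCc3ccccc3)c(OCc3ccccc3)c1)[C@H](O)[C@H]2c1c(OCc3ccccc3)cc(OCc3ccccc3)c2c1O[C@H](c1ccc(OCc3ccccc3)c(OCc3ccccc3)c1)[C@H](O)[C@H]2c1c(OCc3ccccc3)cc(OCc3ccccc3)c2c1O[C@H](c1ccc(OCc3ccccc3)c(OCc3ccccc3)c1)[C@H](O)[C@H]2c1c(OCc3ccccc3)cc(OCc3ccccc3)c2c1O[C@H](c1ccc(OCc3ccccc3)c(OCc3ccccc3)c1)[C@H](OCc3ccccc3)C2

A6 | alternative 3 | tris-lactone: three 3,5,7-tris(benzyloxy)chroman-2-one units joined 4β→8 and to C8 of penta-O-benzylepicatechin | c3ccccc3COc1cc(OCc3ccccc3)c2c(c1)OC(=O)[C@H](OCc3ccccc3)[C@H]2c1c(OCc3ccccc3)cc(OCc3ccccc3)c2c1OC(=O)[C@H](OCc3ccccc3)[C@H]2c1c(OCc3ccccc3)cc(OCc3ccccc3)c2c1OC(=O)[C@H](OCc3ccccc3)[C@H]2c1c(OCc3ccccc3)cc(OCc3ccccc3)c2c1O[C@H](c1ccc(OCc3ccccc3)c(OCc3ccccc3)c1)[C@H](OCc3ccccc3)C2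

A7 | alternative 3 | 3,4-bis(benzyloxy)phenylcerium dichloride | Cl[Ce](Cl)c1ccc(OCc2ccccc2)c(OCc2ccccc2)c1

A8 | alternative 3 | eicosa-O-benzylcinnamtannin A2 (all phenols and all four O3 benzylated) | c3ccccc3COc1cc(OCc3ccccc3)c2c(c1)O[C@H](c1ccc(OCc3ccccc3)c(OCc3ccccc3)c1)[C@H](OCc3ccccc3)[C@H]2c1c(OCc3ccccc3)cc(OCc3ccccc3)c2c1O[C@H](c1ccc(OCc3ccccc3)c(OCc3ccccc3)c1)[C@H](OCc3ccccc3)[C@H]2c1c(OCc3ccccc3)cc(OCc3ccccc3)c2c1O[C@H](c1ccc(OCc3ccccc3)c(OCc3ccccc3)c1)[C@H](OCc3ccccc3)[C@H]2c1c(OCc3ccccc3)cc(OCc3ccccc3)c2c1O[C@H](c1ccc(OCc3ccccc3)c(OCc3ccccc3)c1)[C@H](OCc3ccccc3)C2
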